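## Structural features

The target is a 2-arylbenzofuran. Ring A (the benzo ring, C3a to C7a) is fused to the furan ring B (O1, C2, C3), and C2 carries ring C through C1'. Ring A has a phloroglucinol pattern (O1, 4-OH, 6-OH), and C7, between O1 and the 6-hydroxyl, bears a 1,1-dimethylallyl group: a quaternary benzylic carbon carrying a vinyl group. Ring C is a resorcinol (3'-OH, 5'-OH) with linear prenyl groups at C2' and C6', both flanking the C2–C1' bond and each ortho to a hydroxyl. There is no stereocentre and no configurational double bond, and ring C is symmetric about the C1'–C4' axis, so the crowded C2–C1' bond raises no atropisomer question. The fragile groups are the four electron-rich phenols (air oxidation, C-nucleophilic at C5 and C4'), the prenyl groups ortho to hydroxyls (acid closes them to 2,2-dimethylchromans) and the branched C7 chain ortho to a hydroxyl (acid or prolonged heat cyclises or isomerises it). The real difficulty is to place three C5 units with the correct position and connectivity (two linear, one branched) on two similar rings, without exposing finished prenyl phenols to acid and without forming a bond at a ring C carbonyl carbon that already has two ortho substituents. The key step uses the fact that the C2' and C6' chains can be carried as CH2–CH=CH2 with open terminal olefins, whereas the C7 vinyl group sits on a quaternary carbon wedged between O1 and O6. Only the two allyl termini are therefore converted into CH=C(CH3)2.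

## Logic of the disconnections

19 to 17 + 18. The two C=C bonds between the side-chain CH and C(CH3)2 at C2' and C6' are cut. The prenyl group is the acid-labile unit and the one with a linear-versus-branched problem, whereas an allyl group is robust and can be placed by sigmatropy. The last intermediate then carries only monosubstituted olefins and nothing follows the metathesis. The forward step must distinguish among three terminal olefins, avoid migration of the allyl double bonds into conjugation and tolerate four free phenols.

17 to 16. The O–CH2 bonds of the two ring A acetals are cut. These groups are needed only while a single hydroxyl (the future O1) is acylated, and they are removed before any prenyl group exists. The forward step needs an acid that leaves monosubstituted olefins alone.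

16 to 15. The C4'–H bond is traced back to C4'–Br. The bromine is the blocking group of the ring C rearrangement and is removed once it has done its work. The forward step must reduce an aryl bromide in the presence of three olefins and two free phenols.

15 to 14. The C2'–CH2 and C6'–CH2 bonds are cut and the allyl groups returned to O3' and O5'. A [3,3] shift delivers unbranched allyl groups ortho to oxygen, and with C4' blocked there is no positional choice. Placing this step after closure of ring B means that the ring C carbonyl used for ring B never has ortho substituents. The forward step requires that the rest of the molecule survive about 200 °C.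

14 to 7 + 11. C2=C3 and O1–C2 are cut, which divides the molecule into two arenes of similar size. The forward step needs a single free hydroxyl in 7 and an unhindered acyl group in 11.

7 to 6 to 5. The C–P bond and the benzylic C–O bond are cut back to a formyl group, whose carbon becomes C3. The forward steps must spare the acetals.

5 to 4. Two acetal O–C bonds are cut. The forward step must leave the hydroxyl next to the quaternary carbon free.

4 to 3. The bond between ring A and the quaternary carbon is cut and reconnected as an O4 prenyl ether. The [3,3] shift inverts the allyl unit and so gives the branched chain. The two ortho positions are equivalent and the para carbon carries the formyl group, so only one aromatic product is possible. The forward step must stop at the ortho phenol.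

3 to 1 + 2. The O4–CH2 bond is cut. The forward step must alkylate the one hydroxyl that is not hydrogen-bonded to the aldehyde.

11 to 10 to 8 + 9. The ester and the two O-allyl bonds are cut. Both forward steps are routine on an unhindered benzoate.

## Other disconnections considered

Alternative 1: The cut is the C4'–C5' bond of ring C, which opens the ring to the δ-keto ester A1 (methyl ketone at the future C3'/C4', ester at the future C5'). In the forward direction the methyl-ketone enolate of A1 acylates itself on the ester carbonyl (Dieckmann-type closure) to give the all-trans dione A2, which must then be dehydrogenated to the resorcinol and freed of its acetals.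
- In its favour: every ring C substituent is placed by aliphatic C–C bond formation, so no aromatic regiochemistry, blocking halogen or olefin discrimination is needed. The prenyl groups can come from enolate alkylation, and the three stereocentres of A2 disappear on aromatisation. On positional control of the prenyl groups it is the equal of the chosen plan, and better in not depending on a ruthenium catalyst.
- Against it: the dione has to lose four hydrogens in the presence of two trisubstituted olefins, a vinyl group and the benzofuran, and the usual reagents (halogenation–elimination, quinones, metal dehydrogenation) are electrophilic or oxidising toward exactly these groups. The acetals would then be removed with acid when the prenyl phenols already exist. Enolate regiochemistry and retro-Michael loss at the doubly activated benzylic carbon are further concerns.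
- Comparison: the ring-forming condensation is as reliable as the sigmatropic steps of the chosen plan, but the aromatisation is mechanistically much less secure than the metathesis, and building A1 with the benzofuran attached is clearly longer.

Alternative 2: The cut is C2=C3 of the furan with all three C5 units already in place. The ylide from the phosphonium salt A3 attacks its own ester carbonyl and gives the tetrakis(methoxymethyl) ether A4, which is then deprotected.
- In its favour: this is the same ring closure the chosen plan uses in step 8, so on the construction of ring B the two plans are equal. The alternative is better in convergence, since nothing but deprotection follows the union, and it avoids a late metal-catalysed step on a polyphenol.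
- Against it: the aroyl group of A3 carries two ortho prenyl groups. Its ester with the hindered ring A phenol is hard to form, and the carbonyl is twisted and shielded against the ylide. The diprenyl acid would itself require a regiocontrolled double C-prenylation, so the problem solved by the chosen plan would return earlier. The final acid treatment of A4 would expose prenyl groups ortho to nascent hydroxyls to chroman formation.
- Comparison: the chosen plan keeps the Wittig closure on an unhindered ester and defers the acid-sensitive groups to the last step, at the cost of three more operations after the union.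

Alternative 3: The cut removes ring A altogether (C7–C7a, C4–C5, C6–C7, C3a–C4). Irradiation of the furyl diazo ketone A5 would cause Wolff rearrangement, the resulting ketene would add to the siloxyalkyne A6, and ring opening and 6π closure onto the furan would give the benzofuranol A7.
- In its favour: the branched chain is set on the diazo carbon and ends at C7 with no rearrangement and no positional question, and the two ring A oxygens come out differentiated. On regiocontrol within ring A it is better than the chosen plan, which relies on a symmetric Claisen substrate and a selective protection.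
- Against it: A5 needs diazo transfer next to a quaternary carbon, where 1,2-shift in the carbene competes with the Wolff pathway. The photolysis and ketene chemistry run in a molecule with three olefins. A furan carrying the diprenyl aryl group has to be built first, and two different deprotections follow, one of them acidic with the prenyl groups present.
- Comparison: equal or better on ring A regiochemistry, weaker on functional-group tolerance in the key step and on the late acid step, and probably longer.

Key step: step 12

Remark on the chemistry: the C4' bromine is kept as the blocking group for the ring C Claisen rearrangement, but that rearrangement is placed after closure of ring B, because a benzoate flanked by two allyl groups would resist ester cleavage, acylation of the hindered phenol and ylide attack. The metathesis precursor 17 is unchanged by this.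

## Route

Step 1
Reactants: 1 2,4,6-trihydroxybenzaldehyde; 2 prenyl bromide (1-bromo-3-methylbut-2-ene)
Product: 3 2,6-dihydroxy-4-[(3-methylbut-2-en-1-yl)oxy]benzaldehyde
Conditions: K2CO3 (1.0 equiv), 2 (1.0 equiv), acetone, 0 °C to rt
Reagents that add atoms: none
Why: Williamson etherification; one equivalent of base ionises the para hydroxyl, which is the most acidic and the only one not hydrogen-bonded to the formyl group, so O-alkylation should occur at O4.

Step 2
Reactants: 3 2,6-dihydroxy-4-[(3-methylbut-2-en-1-yl)oxy]benzaldehyde
Product: 4 2,4,6-trihydroxy-3-(2-methylbut-3-en-2-yl)benzaldehyde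
Conditions: PhNEt2, 180 °C, argon, short reaction time
Reagents that add atoms: none
Why: Aromatic Claisen rearrangement ([3,3] shift), which inverts the allyl unit and so turns the prenyl ether into the branched C-substituent; the two ortho positions are equivalent and the para carbon carries the formyl group, so the only dienone that can rearomatise is the one leading to 4.

Step 3
Reactants: 4 2,4,6-trihydroxy-3-(2-methylbut-3-en-2-yl)benzaldehyde
Product: 5 2-hydroxy-4,6-bis(methoxymethoxy)-3-(2-methylbut-3-en-2-yl)benzaldehyde
Conditions: MOMCl (2.2 equiv), i-Pr2NEt, CH2Cl2, 0 °C to rt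
Reagents that add atoms: chloromethyl methyl ether, COCCl
Why: Base-mediated acetal ether formation; O4 is the most acidic hydroxyl, and of the two chelated hydroxyls O6 is the one not shielded by the quaternary carbon, so the hydroxyl left free should be the hydrogen-bonded, doubly flanked O2 that becomes the furan oxygen.

Step 4
Reactants: 5 2-hydroxy-4,6-bis(methoxymethoxy)-3-(2-methylbut-3-en-2-yl)benzaldehyde
Product: 6 2-(hydroxymethyl)-3,5-bis(methoxymethoxy)-6-(2-methylbut-3-en-2-yl)phenol
Conditions: NaBH4, THF/MeOH, 0 °C; used crude
Reagents that add atoms: none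
Why: Borohydride reduction of an aromatic aldehyde; the acetals, the vinyl group and the phenol are inert, and the electron-rich ortho-hydroxybenzyl alcohol is not chromatographed, to avoid quinone methide formation.

Step 5
Reactants: 6 2-(hydroxymethyl)-3,5-bis(methoxymethoxy)-6-(2-methylbut-3-en-2-yl)phenol
Product: 7 [2-hydroxy-4,6-bis(methoxymethoxy)-3-(2-methylbut-3-en-2-yl)benzyl]triphenylphosphonium bromide
Conditions: PPh3·HBr (1.0 equiv), MeCN, 0 °C to rt
Reagents that add atoms: triphenylphosphine hydrobromide, Br.c1ccc(cc1)P(c1ccccc1)c1ccccc1
Why: Phosphonium salt formation from an ortho-hydroxybenzyl alcohol: protonation and loss of water give an ortho-quinone methide that is captured by triphenylphosphine; the acid is consumed as the salt forms and the trioxygenated ring ionises at low temperature, which limits exposure of the acetals.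

Step 6
Reactants: 8 methyl 4-bromo-3,5-dihydroxybenzoate; 9 allyl bromide (3-bromoprop-1-ene)
Product: 10 methyl 4-bromo-3,5-bis(prop-2-en-1-yloxy)benzoate
Conditions: K2CO3, 9 (2.4 equiv), DMF, 60 °C
Reagents that add atoms: none
Why: Double Williamson etherification of the two equivalent phenols.

Step 7
Reactants: 10 methyl 4-bromo-3,5-bis(prop-2-en-1-yloxy)benzoate
Product: 11 4-bromo-3,5-bis(prop-2-en-1-yloxy)benzoic acid
Conditions: LiOH, THF/MeOH/H2O, 40 °C; then 1 M HCl
Reagents that add atoms: lithium hydroxide, [Li+].[OH-]
Why: Saponification of a methyl benzoate with no ortho substituent; aryl allyl ethers and the aryl bromide are inert.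

Step 8
Reactants: 7 [2-hydroxy-4,6-bis(methoxymethoxy)-3-(2-methylbut-3-en-2-yl)benzyl]triphenylphosphonium bromide; 11 4-bromo-3,5-bis(prop-2-en-1-yloxy)benzoic acid
Product: 14 2-[4-bromo-3,5-bis(prop-2-en-1-yloxy)phenyl]-4,6-bis(methoxymethoxy)-7-(2-methylbut-3-en-2-yl)-1-benzofuran, via 4-bromo-3,5-bis(allyloxy)benzoyl chloride 12 (not isolated), via O-aroyl phosphonium bromide 13 (not isolated)
Conditions: 11, (COCl)2, DMF (cat.), CH2Cl2, 0 °C to rt, evaporate; then 7, Et3N (3.5 equiv), toluene, rt then 110 °C
Reagents that add atoms: none
Why: Acid chloride formation, O-acylation of the only phenol of 7, then intramolecular Wittig reaction of the triethylamine-generated ylide on the aryl ester carbonyl, the standard phosphonium route to 2-arylbenzofurans. The aroyl group has no ortho substituent, so neither acylation of the hindered phenol nor ylide attack is impeded.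

Step 9
Reactants: 14 2-[4-bromo-3,5-bis(prop-2-en-1-yloxy)phenyl]-4,6-bis(methoxymethoxy)-7-(2-methylbut-3-en-2-yl)-1-benzofuran
Product: 15 2-bromo-5-[4,6-bis(methoxymethoxy)-7-(2-methylbut-3-en-2-yl)-1-benzofuran-2-yl]-4,6-di(prop-2-en-1-yl)benzene-1,3-diol
Conditions: PhNEt2, 200 °C, argon, sealed vessel
Reagents that add atoms: none
Why: Double aromatic Claisen rearrangement; each allyl ether has one ortho position blocked by bromine, so both allyl groups are delivered unbranched to C2' and C6'. The acetals, the benzofuran and the C7 chain, which has no free ortho hydroxyl at this stage, are expected to tolerate the temperature in the basic solvent.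

Step 10
Reactants: 15 2-bromo-5-[4,6-bis(methoxymethoxy)-7-(2-methylbut-3-en-2-yl)-1-benzofuran-2-yl]-4,6-di(prop-2-en-1-yl)benzene-1,3-diol
Product: 16 5-[4,6-bis(methoxymethoxy)-7-(2-methylbut-3-en-2-yl)-1-benzofuran-2-yl]-4,6-di(prop-2-en-1-yl)benzene-1,3-diol
Conditions: Bu3SnH (1.3 equiv), AIBN (cat.), toluene, 90 °C; KF work-up
Reagents that add atoms: none
Why: Radical chain hydrodebromination: the stannyl radical abstracts bromine and the aryl radical takes hydrogen from Bu3SnH. The aryl radical has no olefin within reach for cyclisation, isolated terminal olefins are not reduced under these conditions, and phenols are tolerated.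

Step 11
Reactants: 16 5-[4,6-bis(methoxymethoxy)-7-(2-methylbut-3-en-2-yl)-1-benzofuran-2-yl]-4,6-di(prop-2-en-1-yl)benzene-1,3-diol
Product: 17 2-[3,5-dihydroxy-2,6-di(prop-2-en-1-yl)phenyl]-7-(2-methylbut-3-en-2-yl)-1-benzofuran-4,6-diol
Conditions: HCl (2 M in MeOH), 40 °C, argon
Reagents that add atoms: none
Why: Acid-catalysed acetal exchange with methanol removes both methoxymethyl groups as dimethoxymethane. The molecule carries only monosubstituted olefins at this point, which dilute acid does not protonate; the acid-sensitive prenyl groups are deliberately not yet present.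

Step 12
Reactants: 17 2-[3,5-dihydroxy-2,6-di(prop-2-en-1-yl)phenyl]-7-(2-methylbut-3-en-2-yl)-1-benzofuran-4,6-diol; 18 2-methyl-2-butene
Product: 19 2-[3,5-dihydroxy-2,6-bis(3-methylbut-2-en-1-yl)phenyl]-7-(2-methylbut-3-en-2-yl)-1-benzofuran-4,6-diol (CNP0115465.0)
Conditions: RuCl2(H2IMes)(PCy3)(=CHPh) (second-generation Grubbs catalyst, 10 mol %), 1,4-benzoquinone (10 mol %), CH2Cl2/18 (large excess), 35 °C, argon
Reagents that add atoms: none
Why: Olefin cross-metathesis by the Chauvin mechanism: after loss of PCy3 the benzylidene is exchanged against 18, so isopropylidene and ethylidene ruthenium species carry the chain; each allyl terminus of 17 forms a ruthenacyclobutane whose cycloreversion releases the ArCH2CH=C(CH3)2 unit, and the terminal CH2 leaves as propene. The closest known reaction type is the conversion of allylarenes, free ortho-allylphenols included, into prenylarenes with 2-methyl-2-butene and this catalyst. No ring is closed: the two allyl groups are meta to each other across ring C, the C7 vinyl group is remote and hindered, and the large excess of 18 outruns homodimerisation. No stereocentre and no E/Z element arises, because each new trisubstituted olefin ends in two methyl groups. The selectivity required is reaction at two of three terminal olefins, and the substrate secures it: the C7 vinyl group stands on a quaternary carbon that is also flanked by O1 and the 6-hydroxyl, so it is a slow, non-dimerising olefin that should not form a metallacycle with the substituted carbenes present. Migration of the allyl double bonds into conjugation with ring C by ruthenium hydride species is held back by the 1,4-benzoquinone additive and the mild temperature.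

## Compound list

1 | 2,4,6-trihydroxybenzaldehyde | O=Cc1c(O)cc(O)cc1O | starting material
2 | prenyl bromide (1-bromo-3-methylbut-2-ene) | CC(C)=CCBr | starting material
3 | 2,6-dihydroxy-4-[(3-methylbut-2-en-1-yl)oxy]benzaldehyde | O=Cc1c(O)cc(OCC=C(C)C)cc1O | intermediate
4 | 2,4,6-trihydroxy-3-(2-methylbut-3-en-2-yl)benzaldehyde | O=Cc1c(O)cc(O)c(C(C)(C)C=C)c1O | intermediate
5 | 2-hydroxy-4,6-bis(methoxymethoxy)-3-(2-methylbut-3-en-2-yl)benzaldehyde | O=Cc1c(OCOC)cc(OCOC)c(C(C)(C)C=C)c1O | intermediate
6 | 2-(hydroxymethyl)-3,5-bis(methoxymethoxy)-6-(2-methylbut-3-en-2-yl)phenol | OCc1c(OCOC)cc(OCOC)c(C(C)(C)C=C)c1O | intermediate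
7 | [2-hydroxy-4,6-bis(methoxymethoxy)-3-(2-methylbut-3-en-2-yl)benzyl]triphenylphosphonium bromide | [Br-].Oc1c(C[P+](c2ccccc2)(c2ccccc2)c2ccccc2)c(OCOC)cc(OCOC)c1C(C)(C)C=C | intermediate
8 | methyl 4-bromo-3,5-dihydroxybenzoate | COC(=O)c1cc(O)c(Br)c(O)c1 | starting material
9 | allyl bromide (3-bromoprop-1-ene) | C=CCBr | starting material
10 | methyl 4-bromo-3,5-bis(prop-2-en-1-yloxy)benzoate | COC(=O)c1cc(OCC=C)c(Br)c(OCC=C)c1 | intermediate
11 | 4-bromo-3,5-bis(prop-2-en-1-yloxy)benzoic acid | OC(=O)c1cc(OCC=C)c(Br)c(OCC=C)c1 | intermediate
12 | 4-bromo-3,5-bis(prop-2-en-1-yloxy)benzoyl chloride | ClC(=O)c1cc(OCC=C)c(Br)c(OCC=C)c1 | intermediate (not isolated)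
13 | [2-{[4-bromo-3,5-bis(prop-2-en-1-yloxy)benzoyl]oxy}-4,6-bis(methoxymethoxy)-3-(2-methylbut-3-en-2-yl)benzyl]triphenylphosphonium bromide | [Br-].C=CC(C)(C)c1c(OC(=O)c2cc(OCC=C)c(Br)c(OCC=C)c2)c(C[P+](c2ccccc2)(c2ccccc2)c2ccccc2)c(OCOC)cc1OCOC | intermediate (not isolated)
14 | 2-[4-bromo-3,5-bis(prop-2-en-1-yloxy)phenyl]-4,6-bis(methoxymethoxy)-7-(2-methylbut-3-en-2-yl)-1-benzofuran | C=CC(C)(C)c1c(OCOC)cc(OCOC)c2cc(-c3cc(OCC=C)c(Br)c(OCC=C)c3)oc12 | intermediate
15 | 2-bromo-5-[4,6-bis(methoxymethoxy)-7-(2-methylbut-3-en-2-yl)-1-benzofuran-2-yl]-4,6-di(prop-2-en-1-yl)benzene-1,3-diol | C=CC(C)(C)c1c(OCOC)cc(OCOC)c2cc(-c3c(CC=C)c(O)c(Br)c(O)c3CC=C)oc12 | intermediate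
16 | 5-[4,6-bis(methoxymethoxy)-7-(2-methylbut-3-en-2-yl)-1-benzofuran-2-yl]-4,6-di(prop-2-en-1-yl)benzene-1,3-diol | C=CC(C)(C)c1c(OCOC)cc(OCOC)c2cc(-c3c(CC=C)c(O)cc(O)c3CC=C)oc12 | intermediate
17 | 2-[3,5-dihydroxy-2,6-di(prop-2-en-1-yl)phenyl]-7-(2-methylbut-3-en-2-yl)-1-benzofuran-4,6-diol | C=CCc1c(O)cc(O)c(CC=C)c1-c1cc2c(O)cc(O)c(C(C)(C)C=C)c2o1 | intermediate
18 | 2-methyl-2-butene | CC=C(C)C | starting material
19 | 2-[3,5-dihydroxy-2,6-bis(3-methylbut-2-en-1-yl)phenyl]-7-(2-methylbut-3-en-2-yl)-1-benzofuran-4,6-diol (CNP0115465.0) | C=CC(C)(C)c1c(O)cc(O)c2cc(-c3c(CC=C(C)C)c(O)cc(O)c3CC=C(C)C)oc12 | target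

## Step count and least certain steps

Total: 12 steps. Longest linear sequence: 10 steps (steps 1 to 5 and 8 to 12); the ring C branch is steps 6 and 7.

Step 12 (key step). The most likely failure is migration of the allyl double bonds into conjugation, caused by ruthenium hydride species that form as the catalyst decays; metathesis of the propenyl isomer would then shorten the chain. Slow turnover at the second allyl group, or catalyst deactivation by the chelating, easily oxidised polyphenol, is the next concern. Participation of the C7 vinyl group is considered the least likely fault. The fallback sets out from 17 and returns at 19, and it removes the free phenols from the metathesis without bringing acid back. Acetylation of 17 (Ac2O, pyridine, DMAP) should give 2-[3,5-diacetoxy-2,6-di(prop-2-en-1-yl)phenyl]-7-(2-methylbut-3-en-2-yl)-1-benzofuran-4,6-diyl diacetate F1. Cross-metathesis of this with 18 under RuCl2(H2IMes)(PCy3)(=CHPh) should give the tetraacetate of the target F2. Methanolysis (K2CO3, degassed MeOH, rt, then NH4Cl) should release 19 under conditions that do not cyclise prenyl phenols.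

Step 10. The radical chain may be retarded by the electron-rich phenols, which can act as hydrogen donors to chain carriers, and forcing the reaction could cause hydrostannylation of the terminal olefins. The fallback sets out from 15 and returns at 17, and it replaces the radical reduction by halogen–metal exchange on a fully protected substrate. MOMCl and NaH in DMF should give 2-[4-bromo-3,5-bis(methoxymethoxy)-2,6-di(prop-2-en-1-yl)phenyl]-4,6-bis(methoxymethoxy)-7-(2-methylbut-3-en-2-yl)-1-benzofuran F3. Treatment with t-BuLi (2.1 equiv, THF, −78 °C) and quenching with MeOH should give the debrominated tetrakis(methoxymethyl) ether F4. The conditions of step 11 should then remove all four acetals and give 17.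

Step 9. Prolonged heating of the advanced benzofuran may cause loss of the blocking bromine through delivery of an allyl group to C4', partial acetal cleavage by the phenols as they form, or general thermal degradation before the second shift is complete. The fallback sets out from 10 and returns at 17. It performs the rearrangement on the small benzoate and accepts a hindered acyl transfer in exchange. Heating 10 in PhNEt2 at 200 °C should give methyl 4-bromo-3,5-dihydroxy-2,6-di(prop-2-en-1-yl)benzoate F5. MOMCl and i-Pr2NEt should give methyl 4-bromo-3,5-bis(methoxymethoxy)-2,6-di(prop-2-en-1-yl)benzoate F6. Because the carbonyl is shielded, the methyl group is removed by substitution at carbon (LiI, pyridine, reflux) to give 4-bromo-3,5-bis(methoxymethoxy)-2,6-di(prop-2-en-1-yl)benzoic acid F7. 1-Chloro-N,N,2-trimethylpropenylamine should convert this under neutral conditions into 4-bromo-3,5-bis(methoxymethoxy)-2,6-di(prop-2-en-1-yl)benzoyl chloride F8. With 7 and Et3N in hot xylene this should pass through the O-aroyl phosphonium bromide F9 to F3, and from there as in the fallback of step 10 through F4 to 17.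

Step 2. The branched product has free hydroxyls on both sides of the new chain, so continued heating may cause an ene-type shift (abnormal Claisen) or ring closure onto the vinyl group. Ionisation of the ether, with loss or 1,3-transfer of the prenyl group, is also possible. The fallback sets out from 1 and returns at 5. It fixes the protection pattern first and runs the rearrangement catalytically at low temperature. MOMCl (2 equiv) and i-Pr2NEt should give 2-hydroxy-4,6-bis(methoxymethoxy)benzaldehyde F10. Prenyl bromide and K2CO3 should give 4,6-bis(methoxymethoxy)-2-[(3-methylbut-2-en-1-yl)oxy]benzaldehyde F11. Eu(fod)3 (cat.) in CHCl3 at 25 to 40 °C should promote the ortho shift to 5, and the reaction must be stopped before the slower Cope shift to C5 sets in.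

Step 3. Acetal formation at O2 instead of O6, or at all three oxygens, would misplace the free hydroxyl and lead to the 5-substituted benzofuran. The fallback sets out from 3 and returns at 5. It introduces the O6 acetal while the two chelated hydroxyls are still equivalent. MOMCl (1.1 equiv) and i-Pr2NEt should give 2-hydroxy-6-(methoxymethoxy)-4-[(3-methylbut-2-en-1-yl)oxy]benzaldehyde F12. Claisen rearrangement (PhNEt2, 180 °C) should give 2,4-dihydroxy-6-(methoxymethoxy)-3-(2-methylbut-3-en-2-yl)benzaldehyde F13; the position between the chelated hydroxyl and the ether oxygen is favoured by chelation-induced bond fixation and by the bulk of the acetal on the other side. A second MOMCl treatment, which should reach only the non-chelated 4-hydroxyl, gives 5.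

## Further compounds

F1 | step 12 | 2-[3,5-diacetoxy-2,6-di(prop-2-en-1-yl)phenyl]-7-(2-methylbut-3-en-2-yl)-1-benzofuran-4,6-diyl diacetate | C=CCc1c(OC(C)=O)cc(OC(C)=O)c(CC=C)c1-c1cc2c(OC(C)=O)cc(OC(C)=O)c(C(C)(C)C=C)c2o1
F2 | step 12 | 2-[3,5-diacetoxy-2,6-bis(3-methylbut-2-en-1-yl)phenyl]-7-(2-methylbut-3-en-2-yl)-1-benzofuran-4,6-diyl diacetate | C=CC(C)(C)c1c(OC(C)=O)cc(OC(C)=O)c2cc(-c3c(CC=C(C)C)c(OC(C)=O)cc(OC(C)=O)c3CC=C(C)C)oc12
F3 | step 10 | 2-[4-bromo-3,5-bis(methoxymethoxy)-2,6-di(prop-2-en-1-yl)phenyl]-4,6-bis(methoxymethoxy)-7-(2-methylbut-3-en-2-yl)-1-benzofuran | C=CC(C)(C)c1c(OCOC)cc(OCOC)c2cc(-c3c(CC=C)c(OCOC)c(Br)c(OCOC)c3CC=C)oc12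
F4 | step 10 | 2-[3,5-bis(methoxymethoxy)-2,6-di(prop-2-en-1-yl)phenyl]-4,6-bis(methoxymethoxy)-7-(2-methylbut-3-en-2-yl)-1-benzofuran | C=CC(C)(C)c1c(OCOC)cc(OCOC)c2cc(-c3c(CC=C)c(OCOC)cc(OCOC)c3CC=C)oc12
F5 | step 9 | methyl 4-bromo-3,5-dihydroxy-2,6-di(prop-2-en-1-yl)benzoate | COC(=O)c1c(CC=C)c(O)c(Br)c(O)c1CC=C
F6 | step 9 | methyl 4-bromo-3,5-bis(methoxymethoxy)-2,6-di(prop-2-en-1-yl)benzoate | COC(=O)c1c(CC=C)c(OCOC)c(Br)c(OCOC)c1CC=C
F7 | step 9 | 4-bromo-3,5-bis(methoxymethoxy)-2,6-di(prop-2-en-1-yl)benzoic acid | OC(=O)c1c(CC=C)c(OCOC)c(Br)c(OCOC)c1CC=C
F8 | step 9 | 4-bromo-3,5-bis(methoxymethoxy)-2,6-di(prop-2-en-1-yl)benzoyl chloride | ClC(=O)c1c(CC=C)c(OCOC)c(Br)c(OCOC)c1CC=C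
F9 | step 9 | [2-{[4-bromo-3,5-bis(methoxymethoxy)-2,6-di(prop-2-en-1-yl)benzoyl]oxy}-4,6-bis(methoxymethoxy)-3-(2-methylbut-3-en-2-yl)benzyl]triphenylphosphonium bromide | [Br-].C=CC(C)(C)c1c(OC(=O)c2c(CC=C)c(OCOC)c(Br)c(OCOC)c2CC=C)c(C[P+](c2ccccc2)(c2ccccc2)c2ccccc2)c(OCOC)cc1OCOC
F10 | step 2 | 2-hydroxy-4,6-bis(methoxymethoxy)benzaldehyde | O=Cc1c(O)cc(OCOC)cc1OCOC
F11 | step 2 | 4,6-bis(methoxymethoxy)-2-[(3-methylbut-2-en-1-yl)oxy]benzaldehyde | O=Cc1c(OCC=C(C)C)cc(OCOC)cc1OCOC
F12 | step 3 | 2-hydroxy-6-(methoxymethoxy)-4-[(3-methylbut-2-en-1-yl)oxy]benzaldehyde | O=Cc1c(O)cc(OCC=C(C)C)cc1OCOC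
F13 | step 3 | 2,4-dihydroxy-6-(methoxymethoxy)-3-(2-methylbut-3-en-2-yl)benzaldehyde | O=Cc1c(OCOC)cc(O)c(C(C)(C)C=C)c1O
A1 | alternative 1 | methyl 4-acetyl-3-[4,6-bis(methoxymethoxy)-7-(2-methylbut-3-en-2-yl)-1-benzofuran-2-yl]-7-methyl-2-(3-methylbut-2-en-1-yl)oct-6-enoate (mixture of diastereomers) | COC(=O)C(CC=C(C)C)C(c1cc2c(OCOC)cc(OCOC)c(C(C)(C)C=C)c2o1)C(CC=C(C)C)C(C)=O
A2 | alternative 1 | all-trans 5-[4,6-bis(methoxymethoxy)-7-(2-methylbut-3-en-2-yl)-1-benzofuran-2-yl]-4,6-bis(3-methylbut-2-en-1-yl)cyclohexane-1,3-dione | O=C1CC(=O)[C@@H](CC=C(C)C)[C@H](c2cc3c(OCOC)cc(OCOC)c(C(C)(C)C=C)c3o2)[C@H]1CC=C(C)C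
A3 | alternative 2 | [2-{[3,5-bis(methoxymethoxy)-2,6-bis(3-methylbut-2-en-1-yl)benzoyl]oxy}-4,6-bis(methoxymethoxy)-3-(2-methylbut-3-en-2-yl)benzyl]triphenylphosphonium bromide | [Br-].C=CC(C)(C)c1c(OC(=O)c2c(CC=C(C)C)c(OCOC)cc(OCOC)c2CC=C(C)C)c(C[P+](c2ccccc2)(c2ccccc2)c2ccccc2)c(OCOC)cc1OCOC
A4 | alternative 2 | 2-[3,5-bis(methoxymethoxy)-2,6-bis(3-methylbut-2-en-1-yl)phenyl]-4,6-bis(methoxymethoxy)-7-(2-methylbut-3-en-2-yl)-1-benzofuran | C=CC(C)(C)c1c(OCOC)cc(OCOC)c2cc(-c3c(CC=C(C)C)c(OCOC)cc(OCOC)c3CC=C(C)C)oc12
A5 | alternative 3 | 1-{5-[3,5-bis(methoxymethoxy)-2,6-bis(3-methylbut-2-en-1-yl)phenyl]furan-2-yl}-2-diazo-3,3-dimethylpent-4-en-1-one | C=CC(C)(C)C(=[N+]=[N-])C(=O)c1ccc(-c2c(CC=C(C)C)c(OCOC)cc(OCOC)c2CC=C(C)C)o1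
A6 | alternative 3 | (triisopropylsilyloxy)ethyne | C#CO[Si](C(C)C)(C(C)C)C(C)C
A7 | alternative 3 | 2-[3,5-bis(methoxymethoxy)-2,6-bis(3-methylbut-2-en-1-yl)phenyl]-7-(2-methylbut-3-en-2-yl)-6-(triisopropylsilyloxy)-1-benzofuran-4-ol | C=CC(C)(C)c1c(O[Si](C(C)C)(C(C)C)C(C)C)cc(O)c2cc(-c3c(CC=C(C)C)c(OCOC)cc(OCOC)c3CC=C(C)C)oc12
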